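**Retrosynthetic overview**

1. The target is methyl shikimate (carbocycle C1–C6: ester on C1, C1=C2, oxygen on C3, C4 and C5; 3,4-cis, 4,5-trans; 3R,4S,5R) with (E)-3-methylpent-2-enoyl groups on O3 and O5. The O3 ester is disconnected by palladium-catalysed opening of a 3,4-cyclic carbonate with the acid (this also frees O4–H), the O5 ester by Steglich esterification.
2. Enabling feature: O5 sits 1,4 across the carbocycle from the vinylic C2, and C1 between them carries an enolisable ester. C2–C1(CO2Me)–C6–C5 plus O5 is therefore a furan 3-ester in disguise; O5 can act as a temporary one-atom bridge from C5 to C2 (7-oxabicyclo[2.2.1]heptane), and the C2–O bond, absent from the target, is cut later by E1cB with formation of C1=C2.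
3. Key disconnection: Diels–Alder reaction of methyl furan-3-carboxylate with vinylene carbonate (the cis-3,4-diol as a symmetric two-carbon dienophile), forming C2–C3 and C4–C5. The endo adduct has the carbonate anti to the bridge, which is the 3,4-cis/4,5-trans pattern.
4. Ring order: carbocycle and oxygen bridge together in step 1 (the dioxolanone ring is brought in intact); bridge opened in step 3; dioxolanone opened in step 6.
5. The cycloadduct is racemic; the absolute configuration is secured by lipase resolution of the C5 acetate (step 4).

Key step: step 1

Assumption: (E)-3-methylpent-2-enoic acid is bought as the pure E isomer (offered as trans-3-methyl-2-pentenoic acid); racemic compounds are drawn as the enantiomer that leads to the target.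

**Route**

Step 1
Reactants: 1 methyl furan-3-carboxylate; 2 vinylene carbonate (1,3-dioxol-2-one)
Product: 3 racemic endo cycloadduct methyl 2-oxo-3a,4,7,7a-tetrahydro-4,7-epoxy-1,3-benzodioxole-5-carboxylate (carbonate ring anti to the oxygen bridge)
Conditions: 2 (3 equiv), CH2Cl2 (minimum), hydroquinone (trace), 1.2 GPa, 50 °C; crystallisation or chromatography to remove any exo isomer
Reagents that add atoms: none
Why: Concerted suprafacial Diels–Alder [4+2] cycloaddition in which furan C2 and C5 of 1 bond to the two alkene carbons of 2, making C2–C3 and C4–C5 of the future cyclohexene at once; the closest known reaction type is the thermal or high-pressure cycloaddition of furan itself with vinylene carbonate or maleic anhydride. The six-membered carbocycle is closed by intermolecular [4+2] cycloaddition, and because the diene is a furan its ring oxygen becomes a one-atom bridge from C5 to C2, so the two oxolane rings of the 7-oxabicyclo[2.2.1]heptene arise in the same event (the dioxolanone ring comes in intact with 2). C3 and C4 become cis because addition to the Z alkene is suprafacial, C2 and C5 carry the bridge on one face because both belong to the planar furan, and the endo transition state puts the carbonate anti to the bridge, which is the 3,4-cis/4,5-trans pattern of the target. The step needs endo over exo selectivity: endo is the kinetic mode for cyclic cis dienophiles with furans, and pressure at low temperature should keep the reaction under kinetic control by suppressing cycloreversion and favouring the more compact transition state. No regiochemical question arises because 2 is symmetric, which is why the deactivating but needed ester can be carried on furan C3. The adduct is racemic and the absolute configuration is fixed in step 4.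

Step 2
Reactants: 3 racemic endo cycloadduct
Product: 4 racemic methyl 2-oxohexahydro-4,7-epoxy-1,3-benzodioxole-5-carboxylate (carbonate and ester both endo)
Conditions: H2 (1 atm), Pd/C (palladium on carbon, 5 wt %), EtOAc, rt
Reagents that add atoms: none
Why: Heterogeneous catalytic hydrogenation should add H2 syn to the strained, ester-conjugated C1=C6 bond from the exo face (the endo face is covered by the carbonate ring), which places the ester endo at C1 (a centre erased again in step 3) and removes the possibility of cycloreversion.

Step 3
Reactants: 4 racemic saturated bicyclic ester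
Product: 7 racemic methyl 5-O-acetyl-3,4-O-carbonylshikimate, via lithium ester enolate 5 (not isolated), via lithium alkoxide 6 (not isolated)
Conditions: LiN(SiMe3)2 (1.1 equiv), THF, −78 to −40 °C; then Ac2O (1.5 equiv), −78 to 0 °C; aq NH4Cl
Reagents that add atoms: acetic anhydride, CC(=O)OC(C)=O
Why: Deprotonation alpha to the ester gives enolate 5, which should undergo E1cB beta-elimination of the bridgehead C2–O bond (the standard base-induced opening of 7-oxabicyclo[2.2.1]heptane-2-carboxylates, driven by strain release and conjugation) to give alkoxide 6 with C1=C2 in place and C3, C4 and C5 untouched; O-acetylation in the same flask caps the alkoxide before it can add to the neighbouring carbonate and supplies the ester needed for the resolution.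

Step 4
Reactants: 7 racemic methyl 5-O-acetyl-3,4-O-carbonylshikimate
Product: 8 methyl (3R,4S,5R)-3,4-O-carbonylshikimate (free 5-OH)
Conditions: immobilised Candida antarctica lipase B (Novozym 435), n-BuOH (3 equiv), MTBE, 35 °C, stopped just short of half conversion; chromatography
Reagents that add atoms: none
Why: Lipase-catalysed kinetic resolution by transesterification of a secondary acetate: by the empirical size rule for lipases (C4 with its oxygen substituent as the large group, C6H2 as the medium one) and in line with the resolution of trans-2-substituted cycloalkanol esters, the (5R)-acetate should be cleaved much faster, releasing 8 and leaving the (3S,4R,5S)-acetate of 7 behind for removal; this fixes the absolute configuration, and the enantiomeric purity of 8 is to be checked and if needed raised by recrystallisation.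

Step 5
Reactants: 8 methyl (3R,4S,5R)-3,4-O-carbonylshikimate; 9 (E)-3-methylpent-2-enoic acid
Product: 11 methyl (3R,4S,5R)-3,4-O-carbonyl-5-O-[(E)-3-methylpent-2-enoyl]shikimate, via O-acylisourea 10 (not isolated)
Conditions: 9 (1.2 equiv), DCC (1.2 equiv), DMAP (0.1 equiv), CH2Cl2, 0 °C to rt
Reagents that add atoms: none
Why: Steglich esterification (DCC activation of 9 to O-acylisourea 10, then DMAP-catalysed acyl transfer) of the only free hydroxyl; the absence of strong base and the low temperature should preserve the E geometry of the beta,beta-disubstituted enoyl group and leave the carbonate and the C5 configuration untouched.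

Step 6
Reactants: 11 methyl (3R,4S,5R)-3,4-O-carbonyl-5-O-[(E)-3-methylpent-2-enoyl]shikimate; 9 (E)-3-methylpent-2-enoic acid
Product: 12 methyl (3R,4S,5R)-4-hydroxy-3,5-bis{[(E)-3-methylpent-2-enoyl]oxy}cyclohex-1-ene-1-carboxylate (target)
Conditions: Pd(PPh3)4 (5 mol %), 9 (1.5 equiv), THF, 0 °C to rt
Reagents that add atoms: none
Why: Tsuji–Trost-type decarboxylative allylic substitution, as in the known palladium-catalysed openings of vinyl epoxides and vinyl cyclic carbonates by carboxylic acids: zerovalent palladium ionises the only allylic C–O bond (C3–O of the carbonate) with inversion, CO2 is lost, the O4 alkoxide is protonated by 9, and the carboxylate attacks the allyl terminus C3 anti to palladium (second inversion, net retention, cis to O4) rather than the ester-bearing, fully substituted terminus C1, so O3 is acylated and O4–H released in one operation.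

**Compound list**

1 | methyl furan-3-carboxylate | COC(=O)c1ccoc1 | starting material
2 | vinylene carbonate (1,3-dioxol-2-one) | O=C1OC=CO1 | starting material
3 | racemic endo cycloadduct methyl 2-oxo-3a,4,7,7a-tetrahydro-4,7-epoxy-1,3-benzodioxole-5-carboxylate (carbonate anti to the oxygen bridge) | O=C3O[C@@H]1[C@@H]2C(C(=O)OC)=C[C@@H](O2)[C@@H]1O3 | intermediate
4 | racemic methyl 2-oxohexahydro-4,7-epoxy-1,3-benzodioxole-5-carboxylate (carbonate and ester endo) | O=C3O[C@@H]1[C@@H]2[C@H](C(=O)OC)C[C@@H](O2)[C@@H]1O3 | intermediate
5 | lithium ester enolate of 4 | O=C3O[C@@H]1[C@@H]2C(=C(OC)O[Li])C[C@@H](O2)[C@@H]1O3 | intermediate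
6 | lithium 5-alkoxide of racemic methyl 3,4-O-carbonylshikimate | O=C3O[C@@H]1C=C(C(=O)OC)C[C@@H](O[Li])[C@@H]1O3 | intermediate
7 | racemic methyl 5-O-acetyl-3,4-O-carbonylshikimate | O=C3O[C@@H]1C=C(C(=O)OC)C[C@@H](OC(C)=O)[C@@H]1O3 | intermediate
8 | methyl (3R,4S,5R)-3,4-O-carbonylshikimate | O=C3O[C@@H]1C=C(C(=O)OC)C[C@@H](O)[C@@H]1O3 | intermediate
9 | (E)-3-methylpent-2-enoic acid | CC/C(C)=C/C(=O)O | starting material
10 | O-acylisourea from 9 and DCC | CC/C(C)=C/C(=O)OC(=NC1CCCCC1)NC1CCCCC1 | intermediate
11 | methyl (3R,4S,5R)-3,4-O-carbonyl-5-O-[(E)-3-methylpent-2-enoyl]shikimate | O=C3O[C@@H]1C=C(C(=O)OC)C[C@@H](OC(=O)/C=C(\C)CC)[C@@H]1O3 | intermediate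
12 | methyl (3R,4S,5R)-4-hydroxy-3,5-bis{[(E)-3-methylpent-2-enoyl]oxy}cyclohex-1-ene-1-carboxylate | CC/C(C)=C/C(=O)O[C@@H]1C=C(C(=O)OC)C[C@@H](OC(=O)/C=C(\C)CC)[C@@H]1O | target

**Summary**

Total step count: 6
Longest linear sequence: 6 steps (1 and 2 to 12)

Steps most likely to fail:

Step 1. The ester lowers the diene reactivity of the furan, so the cycloaddition may be slow, and forcing it thermally invites cycloreversion and loss of endo selectivity. The fallback sets out from 2 and uses commercial 3-bromofuran in place of 1; a halogen makes the furan a better diene and its adducts less prone to cycloreversion. The same cycloaddition should give racemic endo 5-bromo-3a,4,7,7a-tetrahydro-4,7-epoxy-1,3-benzodioxol-2-one F1. Methoxycarbonylation of the vinyl bromide (CO 1 atm, Pd(OAc)2, 1,3-bis(diphenylphosphino)propane, MeOH 5 equiv, Et3N, DMF, 60 °C) then returns to the route at 3.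

Step 4. The lipase may discriminate poorly between the enantiomeric acetates, or attack the cyclic carbonate. The fallback replaces resolution by catalytic desymmetrisation and sets out from 2 and parent furan.
- The known cycloaddition gives meso endo 3a,4,7,7a-tetrahydro-4,7-epoxy-1,3-benzodioxol-2-one F2.
- Rhodium-catalysed asymmetric hydroformylation (Rh(acac)(CO)2, chiral bisphospholane ligand, CO/H2, toluene) should place a formyl group exo on one of the two enantiotopic alkene carbons, giving exo-5-formylhexahydro-4,7-epoxy-1,3-benzodioxol-2-one F3. The ligand enantiomer is chosen so that the formylated carbon becomes C1 of the natural series.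
- Pinnick oxidation (NaClO2, NaH2PO4, 2-methylbut-2-ene) gives the exo carboxylic acid F4, and Me3SiCHN2 in MeOH gives the exo methyl ester F5, the C1 epimer of the natural-series enantiomer of 4.
- LiN(SiMe3)2 as in step 3, but with an AcOH quench, passes through the single enantiomers of 5 and 6 and rejoins the route at 8.

Step 6. The allylpalladium intermediate may undergo beta-hydride elimination and aromatisation, or C3 may lose its configuration through repeated ionisation. The fallback sets out from 11. Mild methanolysis of the cyclic carbonate (K2CO3 cat., MeOH, 0 °C; the hindered enoate and the conjugated methyl ester should react far more slowly) gives methyl 5-O-[(E)-3-methylpent-2-enoyl]shikimate F6. A second Steglich esterification with one equivalent of 9 (DCC, DMAP, CH2Cl2, −20 °C) is expected to take the allylic O3 rather than O4, which is flanked on both sides by oxygen substituents and is the least accessible hydroxyl, and returns to the route at 12.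

**Further compounds**

F1 | step 1 | racemic endo 5-bromo-3a,4,7,7a-tetrahydro-4,7-epoxy-1,3-benzodioxol-2-one | O=C3O[C@@H]1[C@@H]2C(Br)=C[C@@H](O2)[C@@H]1O3
F2 | step 4 | meso endo 3a,4,7,7a-tetrahydro-4,7-epoxy-1,3-benzodioxol-2-one | O=C3O[C@@H]1[C@@H]2C=C[C@@H](O2)[C@@H]1O3
F3 | step 4 | exo-5-formylhexahydro-4,7-epoxy-1,3-benzodioxol-2-one (carbonate endo, single enantiomer) | O=C3O[C@@H]1[C@@H]2[C@@H](C=O)C[C@@H](O2)[C@@H]1O3
F4 | step 4 | exo-2-oxohexahydro-4,7-epoxy-1,3-benzodioxole-5-carboxylic acid (carbonate endo) | O=C3O[C@@H]1[C@@H]2[C@@H](C(=O)O)C[C@@H](O2)[C@@H]1O3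
F5 | step 4 | methyl exo-2-oxohexahydro-4,7-epoxy-1,3-benzodioxole-5-carboxylate (carbonate endo, C1 epimer of 4) | O=C3O[C@@H]1[C@@H]2[C@@H](C(=O)OC)C[C@@H](O2)[C@@H]1O3
F6 | step 6 | methyl (3R,4R,5R)-3,4-dihydroxy-5-{[(E)-3-methylpent-2-enoyl]oxy}cyclohex-1-ene-1-carboxylate | O[C@@H]1C=C(C(=O)OC)C[C@@H](OC(=O)/C=C(\C)CC)[C@@H]1O
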